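**Retrosynthetic overview**
- Gancaonin J ⇒ davidigenin (2',4,4'-trihydroxydihydrochalcone): each C-prenyl group is traced back to an aryl O–C(CH3)2CH=CH2 ether bond at the 4'-oxygen, moved to carbon by a [3,3] shift (first to C3', then to C5').
- That O–C bond ⇒ 4'-phenoxide + η3-(1,1-dimethylallyl)palladium, generated from isobutyl 2-methylbut-3-en-2-yl carbonate (from 2-methylbut-3-en-2-ol and isobutyl chloroformate).
- Davidigenin ⇒ resorcinol + 3-(4-hydroxyphenyl)propanoic acid (aryl–acyl bond, Friedel–Crafts acylation).
- No ring is built: both benzene rings are bought.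

Assumption: Gancaonin J has no stereocentre and no E/Z-stereogenic double bond, so "the single enantiomer given" is read as the one achiral structure of the SMILES.

**Step 1**
Reactants: 1 resorcinol; 2 3-(4-hydroxyphenyl)propanoic acid (phloretic acid)
Product: 3 davidigenin, 1-(2,4-dihydroxyphenyl)-3-(4-hydroxyphenyl)propan-1-one
Conditions: BF3·OEt2 (neat, solvent and promoter), 1 (1.2 equiv), 90 °C, 2 h; aq. NaOAc work-up
Reagents that add atoms: none
Why: Friedel–Crafts (Nencki-type) acylation in which the BF3-activated acid attacks resorcinol at C4 (para to one OH, ortho to the other), the chelated ketone product is deactivated against a second acylation, and the less activated mono-phenol ring of 2 does not compete; water is the only co-product.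

**Step 2**
Reactants: 4 2-methylbut-3-en-2-ol; 5 isobutyl chloroformate
Product: 7 isobutyl 2-methylbut-3-en-2-yl carbonate, via lithium 2-methylbut-3-en-2-olate 6 (not isolated)
Conditions: n-BuLi (1.05 equiv), THF, −78 → 0 °C; then 5 (1.1 equiv), 0 °C → rt
Reagents that add atoms: none
Why: n-BuLi turns the tertiary alcohol into lithium alkoxide 6, which is O-acylated by the chloroformate (addition–elimination with loss of LiCl), the standard mixed-carbonate synthesis for hindered allylic alcohols.

**Step 3**
Reactants: 3 davidigenin; 7 isobutyl 2-methylbut-3-en-2-yl carbonate (2.3 equiv in two portions)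
Product: 11 Gancaonin J, via 4'-O-tert-prenyl ether 8 (not isolated), via 3'-prenyldavidigenin 9 (not isolated), via 3'-prenyl-4'-O-tert-prenyl ether 10 (not isolated)
Conditions: Pd(PPh3)4 (5 mol%), 7 (1.1 equiv), THF, 0 °C, 3 h (vent CO2); sealed tube, 120 °C, 6 h; cool to 0 °C, Pd(PPh3)4 (3 mol%), 7 (1.2 equiv), 3 h (vent); sealed tube, 120 °C, 8 h
Reagents that add atoms: none
Why: Proposed new method: an acidity-gated, iterative O-(1,1-dimethylallyl)ation/aromatic Claisen relay in which one phenolic oxygen serves twice, in one flask and beside two other free OH groups, as the entry point for a C-prenyl group; Pd(0) ionises 7 to the η3-(1,1-dimethylallyl)Pd cation and, after loss of CO2, isobutoxide, which is quenched by the most acidic proton present (4'-OH para to the ketone, about 2 pKa units below the B-ring phenol in water and more in THF, while the 2'-OH is tied up in the hydrogen bond to C=O), and the ion-paired 4'-phenoxide attacks the more substituted allyl terminus under kinetic control to make the aryl O–C(CH3)2 bond of 8; heating drives the [3,3] shift to C3' (favoured by bond fixation in the chelated ring, and any C5' isomer converges) and enolisation frees the same 4'-OH in 9, which is again the most acidic site and is etherified by the second charge to 10, whose only open ortho position is C5', so the second [3,3] shift gives 11; residual Pd(0) can only re-ionise 8, 10 or a linear O-prenyl ether to the same ion pair, which drains through the [3,3] exit while the sealed tube retains any isoprene; the closest known reaction types are the Pd-catalysed decarboxylative (Tsuji–Trost) O-reverse-prenylation of phenols with tert-allylic carbonates and the thermal aromatic Claisen rearrangement of 1,1-dimethylallyl aryl ethers, known as separate single-pass steps; no stereocentre is formed.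

**Compound list**
1 | resorcinol (benzene-1,3-diol) | Oc1cccc(O)c1 | starting material
2 | 3-(4-hydroxyphenyl)propanoic acid (phloretic acid) | OC(=O)CCc1ccc(O)cc1 | starting material
3 | davidigenin, 1-(2,4-dihydroxyphenyl)-3-(4-hydroxyphenyl)propan-1-one | O=C(CCc1ccc(O)cc1)c1ccc(O)cc1O | intermediate
4 | 2-methylbut-3-en-2-ol | C=CC(C)(C)O | starting material
5 | isobutyl chloroformate (2-methylpropyl carbonochloridate) | CC(C)COC(Cl)=O | starting material
6 | lithium 2-methylbut-3-en-2-olate | [Li+].[O-]C(C)(C)C=C | intermediate
7 | isobutyl 2-methylbut-3-en-2-yl carbonate | C=CC(C)(C)OC(=O)OCC(C)C | intermediate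
8 | 1-[2-hydroxy-4-(2-methylbut-3-en-2-yloxy)phenyl]-3-(4-hydroxyphenyl)propan-1-one (4'-O-tert-prenyl ether of 3) | C=CC(C)(C)Oc1ccc(C(=O)CCc2ccc(O)cc2)c(O)c1 | intermediate
9 | 1-[2,4-dihydroxy-3-(3-methylbut-2-en-1-yl)phenyl]-3-(4-hydroxyphenyl)propan-1-one (3'-prenyldavidigenin) | CC(C)=CCc1c(O)ccc(C(=O)CCc2ccc(O)cc2)c1O | intermediate
10 | 1-[2-hydroxy-4-(2-methylbut-3-en-2-yloxy)-3-(3-methylbut-2-en-1-yl)phenyl]-3-(4-hydroxyphenyl)propan-1-one | C=CC(C)(C)Oc1ccc(C(=O)CCc2ccc(O)cc2)c(O)c1CC=C(C)C | intermediate
11 | Gancaonin J, 1-[2,4-dihydroxy-3,5-bis(3-methylbut-2-en-1-yl)phenyl]-3-(4-hydroxyphenyl)propan-1-one (achiral) | CC(C)=CCc1cc(C(=O)CCc2ccc(O)cc2)c(O)c(CC=C(C)C)c1O | target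

**Step count**
Total steps: 3. Longest linear sequence: 2 steps (1 → 3 → 11; equally 4 → 7 → 11).

**Steps most likely to fail, with fallbacks**

Step 3 (proposed new relay) is the main risk. Possible failures are O-alkylation of the B-ring phenol in the second pass (the 4'-OH is then flanked by a prenyl group), Pd-mediated loss of the allyl unit as isoprene or build-up of linear O-prenyl ether during heating, and an incomplete [3,3] shift at 120 °C. The fallback uses known chemistry only and sets out from 3. Alkylation of the most acidic OH with 3-chloro-3-methylbut-1-yne (K2CO3 1.1 equiv, KI, CuI cat., acetone, 50 °C) gives 1-[2-hydroxy-4-(2-methylbut-3-yn-2-yloxy)phenyl]-3-(4-hydroxyphenyl)propan-1-one F3. Lindlar semihydrogenation (H2, Pd/CaCO3–Pb, quinoline, EtOAc, rt) converts it to 8, now isolated and free of Pd(0), which is where the fallback rejoins the route. Heating 8 alone (xylene, 130 °C) gives 9, which is isolated. The same propargylation of 9 gives 1-[2-hydroxy-4-(2-methylbut-3-yn-2-yloxy)-3-(3-methylbut-2-en-1-yl)phenyl]-3-(4-hydroxyphenyl)propan-1-one F4, Lindlar reduction gives 10, and heating gives 11.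

Step 1 can fail through self-esterification or oligomerisation of the phenolic acid 2, or through a difficult work-up of boron-bound product. The fallback sets out from 1. A Houben–Hoesch reaction of 1 with 3-(4-hydroxyphenyl)propanenitrile (ZnCl2, dry HCl, Et2O, 0 °C) precipitates 1-(2,4-dihydroxyphenyl)-3-(4-hydroxyphenyl)propan-1-iminium chloride F1. The nitrile cannot self-condense and the iminium salt blocks a second attack. Hydrolysis in boiling water gives 3, where the route is rejoined.

Step 2 can fail through sluggish or unclean acylation of the hindered tertiary alkoxide, or through loss of the carbonate on distillation. The fallback sets out from 5. Acylation of the unhindered primary alcohol 3-methylbut-2-en-1-ol with 5 (pyridine, CH2Cl2, 0 °C) gives isobutyl 3-methylbut-2-en-1-yl carbonate F2. Used in step 3 in place of 7, it is ionised by Pd(0) to the same η3-(1,1-dimethylallyl)palladium cation (known for trisubstituted allylic carbonates and phenols), so the route is rejoined at 8.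

**Further compounds**
F1 | step 1 | 1-(2,4-dihydroxyphenyl)-3-(4-hydroxyphenyl)propan-1-iminium chloride | [NH2+]=C(CCc1ccc(O)cc1)c1ccc(O)cc1O.[Cl-]
F2 | step 2 | isobutyl 3-methylbut-2-en-1-yl carbonate | CC(C)=CCOC(=O)OCC(C)C
F3 | step 3 | 1-[2-hydroxy-4-(2-methylbut-3-yn-2-yloxy)phenyl]-3-(4-hydroxyphenyl)propan-1-one | C#CC(C)(C)Oc1ccc(C(=O)CCc2ccc(O)cc2)c(O)c1
F4 | step 3 | 1-[2-hydroxy-4-(2-methylbut-3-yn-2-yloxy)-3-(3-methylbut-2-en-1-yl)phenyl]-3-(4-hydroxyphenyl)propan-1-one | C#CC(C)(C)Oc1ccc(C(=O)CCc2ccc(O)cc2)c(O)c1CC=C(C)C
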